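The data are simulated for substances that don't exist, noise included.

Watch L.

all flasks: Q 0.50 M

| flask | G | remark | time |
|---|---|---|---|
| south | 0.29 M | run made earlier |  |
| south-east | 1.5 M | run made earlier |  |
| grey | 2.00 M |  | 5.0 h |
| violet | 0.400 M |  | 5.0 h |
| green | 0.500 M |  | 5.0 h |

| run | time / h | Z / % | L / % |
|---|---|---|---|
| south | 0.667 | 3.4 | 4.5 |
| south | 1.33 | 0 | 6.6 |
| south | 2.00 | 3.0 | 7.2 |
| south | 2.50 | 0 | 6.4 |
| south | 3.00 | 1.0 | 5.0 |
| south | 4.00 | 0.9 | 6.6 |
| south-east | 0.250 | 16.7 | 66.1 |
| south-east | 0.667 | 13.6 | 66.3 |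
| south-east | 1.33 | 10.9 | 68.7 |
| south-east | 2.00 | 9.1 | 68.7 |
| south-east | 2.50 | 7.3 | 68.3 |
| south-east | 4.00 | 9.2 | 68.5 |

(standard deviation of a reading: 1 percentage point)

- the analysis behind the earlier runs scatters by 1 percentage point, standard deviation

- which of these holds the largest part of the Q at the end of grey (Z / Q / L)
- which of these holds the largest part of the Q at the end of violet (Z / Q / L)
- which of these holds the largest part of the Q at the end of green (Z / Q / L)
- amount of Z at the end of green, in percent of the Q charged

In south-east, L stood at 66.1 % after 0.250 h and at 68.5 % after 4.00 h, while Z sank from 16.7 % to 9.2 %. So I took L in south-east as finished early and reckoned with end values. I folded each recipe into one number, the charge ratio, meaning equivalents of G per Q. It was 0.580 in south and 3.00 in south-east. From the last readings of those two runs I reckoned: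

power = ln(68.5 % / 6.6 %) / ln(3.00 / 0.580) = 1.42

I call this power, which carries south's L into south-east's L, the steepness. It is a reading, and it says that L climbed faster than the charge ratio. Scaling from south-east gave:

L in green, ratio 1.00: 14.3 %

L in violet, ratio 0.800: 10.4 %

L in grey, ratio 4.00: 103 %

Grey's figure is more than the Q charged, so one number was not enough there. I still chose L for grey. In violet and green I counted what was neither L nor Z as Q, so I chose Q. The steepness gave me no figure for Z.

The forecast said L, Q and Q, with 3.5 % of Z in green, between 1.5 % and 7 %. It held that “these look like equilibrium-limited end states rather than kinetic ones”.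

The flasks gave L, Q and Q, and green ended with 0.00567 % of Z.

    G → D (k = 1.10 min⁻¹)
    Q + G → Z (k = 3.30 M⁻¹ min⁻¹)
    Q + Z → E (k = 0.220 M⁻¹ min⁻¹)
    G + Z → L (k = 4.00 M⁻¹ min⁻¹)

Green's L stood at 14.1 %, against my 14.3 %. Its Q stood at 23.6 %, and E, which holds two Q, stood at 62.3 %, with G, the limiting reagent, at 0 %. For the neighbour of green charged with 1.2 M of G, the steepness gives 49.9 %, and that flask held 52.2 % of L.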